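**Plan**

- Retrosynthesis: the target is cut first at the stilbene C=C (a ring B benzylphosphonate plus a ring A aldehyde), then at two bonds of ring B, C2–C3 and C4–C5 (ring B numbered with C1 at the styryl carbon, C3 at the geranyl carbon, C4 at the hydroxyl carbon).
- Enabling feature: the C4 oxygen with its ortho C3 geranyl group and para C1 carbon substituent maps C3/C4 onto the two carbons of a ketene acetal whose nucleophilic carbon carries the geranyl CH2. C5, C6, C1 and C2 map onto C3, C4, C5 and C6 of a 2-pyrone-5-carboxylate, whose O1–C2 bridge leaves as CO2.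
- Forward: geranyl bromide and acetic acid give geranylacetic acid and its bis(trimethylsilyl) ketene acetal. Cycloaddition with methyl coumalate builds ring B, the only ring made, as methyl 3-geranyl-4-hydroxybenzoate.
- The phenol ester is silylated, reduced and converted to a benzylphosphonate. Ring A enters intact as silylated 3,5-dihydroxybenzaldehyde, and olefination followed by desilylation gives schweinfurthin I.
- Stereochemistry: there is no stereocenter. The (2E) alkene of the chain is bought with geranyl bromide and never touched, and the (E)-stilbene is set by the Horner–Wadsworth–Emmons reaction.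

Key step: step 3

Remark: "geranyl" stands for the (2E)-3,7-dimethylocta-2,6-dien-1-yl group; geranyl bromide of high (2E) purity and a commercial solution of LiN(i-Pr)2 are assumed.

**Route**

Step 1
Reactants: 1 geranyl bromide ((2E)-1-bromo-3,7-dimethylocta-2,6-diene); 2 acetic acid
Product: 4 (4E)-5,9-dimethyldeca-4,8-dienoic acid (geranylacetic acid), via dilithium ethene-1,1-diolate 3 (not isolated)
Conditions: 2 (1.5 equiv), LiN(i-Pr)2 (3.0 equiv), THF–HMPA, 0 °C; then 1, 0 °C → rt; cold 1 M HCl
Reagents that add atoms: none
Why: Alkylation of a carboxylic acid dianion, in which the acetate dianion kept in solution by HMPA displaces the primary allylic bromide by SN2 at C1, so the (2E) alkene is carried over unchanged.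

Step 2
Reactants: 4 (4E)-5,9-dimethyldeca-4,8-dienoic acid
Product: 6 (4E)-5,9-dimethyl-1,1-bis(trimethylsilyloxy)deca-1,4,8-triene (bis(trimethylsilyl) ketene acetal of 4), via dilithium enediolate 5 (not isolated)
Conditions: LiN(i-Pr)2 (2.2 equiv), THF, 0 °C → rt; TMSCl (2.5 equiv), −78 °C → rt; pentane, filtration under Ar, Kugelrohr distillation
Reagents that add atoms: chlorotrimethylsilane, C[Si](C)(C)Cl
Why: Double deprotonation of the acid followed by O,O-silylation of the enediolate is the standard bis-silyl ketene acetal synthesis, and the chain alkenes offer no competing acidic site.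

Step 3
Reactants: 6 (4E)-5,9-dimethyl-1,1-bis(trimethylsilyloxy)deca-1,4,8-triene (1.5 equiv); 7 methyl coumalate (methyl 2-oxo-2H-pyran-5-carboxylate)
Product: 11 methyl 3-geranyl-4-hydroxybenzoate, via bridged lactone cycloadduct 8 (not isolated), via cyclohexadiene bis-silyl ketal 9 (not isolated), via aryl trimethylsilyl ether 10 (not isolated)
Conditions: toluene, 110 °C, sealed tube, Ar; then THF, 10% aq. citric acid, rt
Reagents that add atoms: none
Why: The lactone and ester carbonyls lower the LUMO of 7 and place its largest coefficient on C6, so the electron-rich ketene acetal 6 adds across C3 and C6 in an asynchronous inverse-electron-demand Diels–Alder reaction, its nucleophilic CH carbon bonding to C6 and its disilyloxy carbon to C3; this is the established course of methyl coumalate with ketene dialkyl acetals, including alkyl-substituted ones generated from orthoesters. Ring B thus closes by an intermolecular [4+2] cycloaddition that makes two of its bonds (C2–C3 and C4–C5) in one operation, and the bridged lactone 8 then expels CO2 by retro-Diels–Alder reaction to give diene 9. Loss of trimethylsilanol across the geranyl-bearing CH and the ketal carbon aromatizes 9 to aryl silyl ether 10, which the mild aqueous acid of the work-up cleaves to phenol 11. The sp3 centres of 8 and 9 are formed without control and are erased on aromatization, so no stereocenter has to be set. The selectivity the step needs is regiochemical, oxygen para and geranyl meta to the ester, and it is secured by the union of the most nucleophilic carbon of 6 with the most electrophilic carbon of 7, while the unactivated trisubstituted alkenes of the chain cannot compete as dienophiles in the absence of acid or metal.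

Step 4
Reactants: 11 methyl 3-geranyl-4-hydroxybenzoate
Product: 12 methyl 4-(tert-butyldimethylsilyloxy)-3-geranylbenzoate
Conditions: TBSCl (1.3 equiv), imidazole (2.5 equiv), DMF, rt
Reagents that add atoms: tert-butyldimethylsilyl chloride, CC(C)(C)[Si](C)(C)Cl
Why: Imidazole-promoted silylation of a phenol, to which the ester and the isolated alkenes are inert, masks the para-hydroxyl before the benzylic position is activated.

Step 5
Reactants: 12 methyl 4-(tert-butyldimethylsilyloxy)-3-geranylbenzoate
Product: 13 [4-(tert-butyldimethylsilyloxy)-3-geranylphenyl]methanol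
Conditions: i-Bu2AlH (2.5 equiv), CH2Cl2, −78 → 0 °C; aq. potassium sodium tartrate
Reagents that add atoms: none
Why: Hydride reduction of an aryl ester to the benzylic alcohol with i-Bu2AlH at low temperature leaves the aryl silyl ether and the trisubstituted alkenes untouched.

Step 6
Reactants: 13 [4-(tert-butyldimethylsilyloxy)-3-geranylphenyl]methanol
Product: 14 4-(bromomethyl)-1-(tert-butyldimethylsilyloxy)-2-geranylbenzene
Conditions: CBr4 (1.3 equiv), PPh3 (1.4 equiv), CH2Cl2, 0 °C; short silica plug, used at once
Reagents that add atoms: carbon tetrabromide, BrC(Br)(Br)Br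
Why: The Appel reaction replaces the benzylic hydroxyl by bromide under neutral conditions, avoiding the HBr that could add to the chain alkenes or strip the silyl ether.

Step 7
Reactants: 14 4-(bromomethyl)-1-(tert-butyldimethylsilyloxy)-2-geranylbenzene
Product: 15 diethyl [4-(tert-butyldimethylsilyloxy)-3-geranylbenzyl]phosphonate
Conditions: P(OEt)3 (neat, 4 equiv), 120 °C; excess removed in vacuo
Reagents that add atoms: triethyl phosphite, CCOP(OCC)OCC
Why: Michaelis–Arbuzov reaction of a reactive benzylic bromide with triethyl phosphite, driven by loss of volatile bromoethane, needs no acid or base and so spares the silyl ether and the alkenes.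

Step 8
Reactants: 16 3,5-dihydroxybenzaldehyde
Product: 17 3,5-bis(tert-butyldimethylsilyloxy)benzaldehyde
Conditions: TBSCl (2.4 equiv), imidazole (5 equiv), DMF, rt
Reagents that add atoms: tert-butyldimethylsilyl chloride, CC(C)(C)[Si](C)(C)Cl
Why: Imidazole-promoted silylation caps both phenols and leaves the aldehyde free for the olefination.

Step 9
Reactants: 15 diethyl [4-(tert-butyldimethylsilyloxy)-3-geranylbenzyl]phosphonate; 17 3,5-bis(tert-butyldimethylsilyloxy)benzaldehyde
Product: 19 (E)-1-[4-(tert-butyldimethylsilyloxy)-3-geranylphenyl]-2-[3,5-bis(tert-butyldimethylsilyloxy)phenyl]ethene, via sodium phosphonate carbanion 18 (not isolated)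
Conditions: 15, NaH (1.5 equiv), 15-crown-5 (0.1 equiv), THF, 0 °C; then 17 (1.05 equiv), 0 °C → rt
Reagents that add atoms: none
Why: Horner–Wadsworth–Emmons olefination of a benzylic phosphonate with an aromatic aldehyde gives the (E)-stilbene with high selectivity under these equilibrating conditions, and any partial loss of an aryl silyl group is harmless because all three are removed next.

Step 10
Reactants: 19 (E)-1-[4-(tert-butyldimethylsilyloxy)-3-geranylphenyl]-2-[3,5-bis(tert-butyldimethylsilyloxy)phenyl]ethene
Product: 20 schweinfurthin I, 5-[(E)-2-(3-geranyl-4-hydroxyphenyl)ethenyl]benzene-1,3-diol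
Conditions: Bu4NF (3.6 equiv), AcOH (3.6 equiv), THF, 0 °C → rt, Ar
Reagents that add atoms: none
Why: Fluoride cleavage of the three aryl silyl ethers, buffered with acetic acid so that the electron-rich phenoxides are not exposed to base and air, frees the triphenol without acid that could cyclize the ortho-geranyl phenol.

**Compound list**

1 | geranyl bromide, (2E)-1-bromo-3,7-dimethylocta-2,6-diene | CC(C)=CCC/C(C)=C/CBr | starting material
2 | acetic acid | CC(=O)O | starting material
3 | dilithium ethene-1,1-diolate (dianion of acetic acid) | [Li+].[Li+].C=C([O-])[O-] | intermediate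
4 | (4E)-5,9-dimethyldeca-4,8-dienoic acid (geranylacetic acid) | CC(C)=CCC/C(C)=C/CCC(=O)O | intermediate
5 | dilithium (4E)-5,9-dimethyldeca-1,4,8-triene-1,1-diolate (enediolate of 4) | [Li+].[Li+].CC(C)=CCC/C(C)=C/CC=C([O-])[O-] | intermediate
6 | (4E)-5,9-dimethyl-1,1-bis(trimethylsilyloxy)deca-1,4,8-triene | CC(C)=CCC/C(C)=C/CC=C(O[Si](C)(C)C)O[Si](C)(C)C | intermediate
7 | methyl coumalate, methyl 2-oxo-2H-pyran-5-carboxylate | COC(=O)C1=COC(=O)C=C1 | starting material
8 | methyl 7-geranyl-3-oxo-8,8-bis(trimethylsilyloxy)-2-oxabicyclo[2.2.2]oct-5-ene-6-carboxylate (mixture of diastereomers, sp3 centres undefined) | COC(=O)C1=CC2C(=O)OC1C(C/C=C(\C)CCC=C(C)C)C2(O[Si](C)(C)C)O[Si](C)(C)C | intermediate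
9 | methyl 3-geranyl-4,4-bis(trimethylsilyloxy)cyclohexa-1,5-diene-1-carboxylate (racemic) | COC(=O)C1=CC(C/C=C(\C)CCC=C(C)C)C(O[Si](C)(C)C)(O[Si](C)(C)C)C=C1 | intermediate
10 | methyl 3-geranyl-4-(trimethylsilyloxy)benzoate | COC(=O)c1ccc(O[Si](C)(C)C)c(C/C=C(\C)CCC=C(C)C)c1 | intermediate
11 | methyl 3-geranyl-4-hydroxybenzoate | COC(=O)c1ccc(O)c(C/C=C(\C)CCC=C(C)C)c1 | intermediate
12 | methyl 4-(tert-butyldimethylsilyloxy)-3-geranylbenzoate | COC(=O)c1ccc(O[Si](C)(C)C(C)(C)C)c(C/C=C(\C)CCC=C(C)C)c1 | intermediate
13 | [4-(tert-butyldimethylsilyloxy)-3-geranylphenyl]methanol | OCc1ccc(O[Si](C)(C)C(C)(C)C)c(C/C=C(\C)CCC=C(C)C)c1 | intermediate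
14 | 4-(bromomethyl)-1-(tert-butyldimethylsilyloxy)-2-geranylbenzene | BrCc1ccc(O[Si](C)(C)C(C)(C)C)c(C/C=C(\C)CCC=C(C)C)c1 | intermediate
15 | diethyl [4-(tert-butyldimethylsilyloxy)-3-geranylbenzyl]phosphonate | CCOP(=O)(OCC)Cc1ccc(O[Si](C)(C)C(C)(C)C)c(C/C=C(\C)CCC=C(C)C)c1 | intermediate
16 | 3,5-dihydroxybenzaldehyde | O=Cc1cc(O)cc(O)c1 | starting material
17 | 3,5-bis(tert-butyldimethylsilyloxy)benzaldehyde | O=Cc1cc(O[Si](C)(C)C(C)(C)C)cc(O[Si](C)(C)C(C)(C)C)c1 | intermediate
18 | sodium salt of the benzylic carbanion of phosphonate 15 | [Na+].CCOP(=O)(OCC)[CH-]c1ccc(O[Si](C)(C)C(C)(C)C)c(C/C=C(\C)CCC=C(C)C)c1 | intermediate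
19 | (E)-1-[4-(tert-butyldimethylsilyloxy)-3-geranylphenyl]-2-[3,5-bis(tert-butyldimethylsilyloxy)phenyl]ethene | CC(C)=CCC/C(C)=C/Cc1cc(/C=C/c2cc(O[Si](C)(C)C(C)(C)C)cc(O[Si](C)(C)C(C)(C)C)c2)ccc1O[Si](C)(C)C(C)(C)C | intermediate
20 | schweinfurthin I, 5-[(E)-2-(3-geranyl-4-hydroxyphenyl)ethenyl]benzene-1,3-diol | CC(C)=CCC/C(C)=C/Cc1cc(/C=C/c2cc(O)cc(O)c2)ccc1O | target

**Step count**

Total step count: 10. Longest linear sequence: 9 steps (steps 1 to 7, then 9 and 10); step 8 is the one-step side branch to the ring A aldehyde.

**Steps most likely to fail**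

Step 3. The ketene acetal may add to C6 of the pyrone in the Michael sense only, with silyl transfer and opening of the lactone in place of ring closure. It may also undergo O-to-C silyl migration at 110 °C faster than it cycloadds. In that case ring B is taken from a bought arene and phenol 11 is reached by ortho C-alkylation of a phenoxide, which is known chemistry. The fallback sets out from geranyl bromide 1: methyl 4-hydroxybenzoate F1 is converted with NaH in toluene into sodium 4-(methoxycarbonyl)phenoxide F2, and the tight ion pair in the non-polar medium directs allylation by 1 to the carbon ortho to oxygen. The product is separated from the O-geranyl ether, and the route is rejoined at 11.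

Step 2. Silylation of the dianion may go partly on carbon, and the moisture-sensitive ketene acetal may be lost by hydrolysis during isolation. The fallback sets out from acid 4, which is first converted with TMSCl and Et3N into trimethylsilyl (4E)-5,9-dimethyldeca-4,8-dienoate F3. F3 is then deprotonated with LiN(i-Pr)2 (1.1 equiv) at −78 °C in the presence of TMSCl, so that a monoanionic ester enolate is trapped on oxygen as it forms. LiCl is filtered off under argon and the solution, after exchange of THF for toluene, is carried into the cycloaddition without distillation. The route is rejoined at 6.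

Step 6. The electron-rich para-silyloxybenzyl bromide may ionize during isolation and be lost by oligomerization through a quinone-methide-type cation. The fallback sets out from alcohol 13 and avoids any isolated halide: 13 is heated with ZnI2 (1.5 equiv) and P(OEt)3 (3 equiv) in THF at reflux, the known direct conversion of electron-rich benzylic alcohols into diethyl benzylphosphonates, which exchanges the benzylic C–O bond for C–P in one flask. The route is rejoined at 15, and no compound outside the list is made (F0).

**Further compounds**

F1 | step 3 | methyl 4-hydroxybenzoate | COC(=O)c1ccc(O)cc1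
F2 | step 3 | sodium 4-(methoxycarbonyl)phenoxide | [Na+].COC(=O)c1ccc([O-])cc1
F3 | step 2 | trimethylsilyl (4E)-5,9-dimethyldeca-4,8-dienoate | CC(C)=CCC/C(C)=C/CCC(=O)O[Si](C)(C)C
F0 | step 6 | none | none
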